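## Retrosynthetic overview

1. The C15–O ester bond is cut to give (3R,5S,9R,10S)-labda-7,13E-diene-3,15-diol and a 30-silyloxytriacontanoic acid. The acid is built from two C15 halves of ω-pentadecalactone by a Wittig reaction and hydrogenation.
2. The 3-OH and the C4 gem-dimethyl group are traced back to a bicyclic 4-phenylsulfonyl-3-ketone (methylation, reductive desulfonylation–methylation, hydride reduction).
3. Key disconnection: this trans-decalin is an isomer of a 1-sulfonylbicyclo[3.1.0]hexan-2-one that carries the polyene chain on its cyclopropane apex. A Lewis acid breaks the ring-fusion bond C4–C10, the cyclopentanone C3–C2–C1–C10–C4 takes in C5 and becomes ring A, and C8=C9 closes ring B on C10 in the same event.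
4. Enabling feature: C10, the methyl-bearing quaternary ring-fusion carbon, is bonded to C5 and stands γ to the C3 oxygen. C4, C5 and C10 can therefore be tied into an acceptor-activated cyclopropane whose only tertiary corner lies within six-ring reach of the C8=C9 olefin. An E-C5=C10 olefin encodes the trans fusion of rings A and B.
5. The cyclopropane comes from an acyclic diazo keto sulfone (farnesol C15 + sulfonylacetone C3) by asymmetric intramolecular carbene addition. Ring order: cyclopropane and cyclopentanone first, then rings A and B together.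

Key step: step 7

Numbering: labdane numbering (C1–C20) is used for all intermediates, acyclic ones included.

The bisoxazoline enantiomer is chosen to give the (1S,5S,6S)-cyclopropane in step 6. Both hands of the ligand are equally available.

## Route

Step 1
Reactants: 1 (2E,6E)-farnesol
Product: 2 (2E,6E)-farnesyl pivalate
Conditions: t-BuCOCl, pyridine, DMAP (cat.), CH2Cl2, 0 °C to rt
Reagents that add atoms: pivaloyl chloride CC(C)(C)C(=O)Cl
Why: Simple O-acylation gives a hindered, non-enolisable ester that should survive the later carbanion steps and lower the nucleophilicity of the C13=C14 olefin in the key step.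

Step 2
Reactants: 2 (2E,6E)-farnesyl pivalate
Product: 3 (2E,6E,10E)-12-hydroxy-3,7,11-trimethyldodeca-2,6,10-trien-1-yl pivalate
Conditions: SeO2 (0.3 equiv), t-BuOOH, salicylic acid (cat.), CH2Cl2, 0 °C, stopped at partial conversion
Reagents that add atoms: selenium dioxide O=[Se]=O (oxygen carrier, catalytic); tert-butyl hydroperoxide CC(C)(C)OO (terminal oxygen source)
Why: Riley-type allylic oxidation (ene reaction, then [2,3]-shift) should pick the most electron-rich terminal trisubstituted olefin and deliver the E-allylic alcohol, which fixes the E-C5=C10 geometry.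

Step 3
Reactants: 3 (2E,6E,10E)-12-hydroxy-3,7,11-trimethyldodeca-2,6,10-trien-1-yl pivalate
Product: 4 (2E,6E,10E)-12-bromo-3,7,11-trimethyldodeca-2,6,10-trien-1-yl pivalate
Conditions: CBr4, PPh3, CH2Cl2, −20 to 0 °C
Reagents that add atoms: carbon tetrabromide BrC(Br)(Br)Br
Why: The Appel reaction converts the primary allylic alcohol under neutral conditions without allylic transposition or loss of olefin geometry.

Step 4
Reactants: 4 (2E,6E,10E)-12-bromo-3,7,11-trimethyldodeca-2,6,10-trien-1-yl pivalate; 5 1-(phenylsulfonyl)propan-2-one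
Product: 7 (2E,6E,10E)-3,7,11-trimethyl-14-oxo-15-(phenylsulfonyl)pentadeca-2,6,10-trien-1-yl pivalate, via sulfonylacetone dianion 6 (not isolated)
Conditions: 5, NaH, THF, 0 °C; n-BuLi, 0 °C; then 4, −78 to 0 °C; AcOH quench
Reagents that add atoms: none
Why: In this γ-alkylation of a β-keto sulfone 1,3-dianion the last-formed, less stabilised terminal carbanion attacks the primary allylic bromide by SN2, joins C1 to C2 and leaves the hindered pivalate alone.

Step 5
Reactants: 7 (2E,6E,10E)-3,7,11-trimethyl-14-oxo-15-(phenylsulfonyl)pentadeca-2,6,10-trien-1-yl pivalate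
Product: 8 (2E,6E,10E)-15-diazo-3,7,11-trimethyl-14-oxo-15-(phenylsulfonyl)pentadeca-2,6,10-trien-1-yl pivalate
Conditions: 4-acetamidobenzenesulfonyl azide, Et3N, MeCN, 0 °C to rt
Reagents that add atoms: 4-acetamidobenzenesulfonyl azide CC(=O)Nc1ccc(cc1)S(=O)(=O)N=[N+]=[N-]
Why: Regitz diazo transfer takes place only at the doubly activated methylene C4.

Step 6
Reactants: 8 (2E,6E,10E)-15-diazo-3,7,11-trimethyl-14-oxo-15-(phenylsulfonyl)pentadeca-2,6,10-trien-1-yl pivalate
Product: 9 (2E,6E)-3,7-dimethyl-9-[(1S,5S,6S)-5-methyl-2-oxo-1-(phenylsulfonyl)bicyclo[3.1.0]hexan-6-yl]nona-2,6-dien-1-yl pivalate (chain exo, cis to the 5-methyl group)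
Conditions: (CuOTf)2·C6H6 (5 mol %), 2,2'-(propane-2,2-diyl)bis(4-isopropyl-4,5-dihydrooxazole) (12 mol %, of the appropriate hand for 9), toluene, slow addition of 8, rt to 50 °C
Reagents that add atoms: none
Why: This is a catalytic asymmetric intramolecular cyclopropanation of an α-diazo-β-keto sulfone by a monovalent copper bisoxazoline carbenoid, in which only the C5=C10 olefin gives a five-membered tether ring, the syn addition turns the E geometry into the relative configuration of C4, C5 and C10 (chain exo), and the ligand chooses the olefin face and thereby the absolute configuration.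

Step 7
Reactants: 9 (2E,6E)-3,7-dimethyl-9-[(1S,5S,6S)-5-methyl-2-oxo-1-(phenylsulfonyl)bicyclo[3.1.0]hexan-6-yl]nona-2,6-dien-1-yl pivalate
Product: 10 (4R,5S,9R,10S)-3-oxo-4-(phenylsulfonyl)-18,19-dinorlabda-7,13E-dien-15-yl pivalate (trans-decalin, sulfonyl group equatorial)
Conditions: SnCl4 (20 mol %), CH2Cl2 (0.01 M), −78 to −20 °C; then aq NaHCO3
Reagents that add atoms: none
Why: Proposed new method: SnCl4 binds the ketone and a sulfonyl oxygen of 9 and polarises the ring-fusion bond C4–C10 of the bicyclo[3.1.0]hexanone, the C8=C9 olefin (held by the C6–C7 tether on the apex C5) attacks C10 from the rear of that bond, the cyclopentanone (C3, C2, C1, C10, C4) thereby takes in C5 and becomes six-membered ring A while the keto sulfone enolate departs, and the C8 cation loses the axial 7-H, which ends on the enolate (net isomerisation, SnCl4 turns over). The closest known reaction types are the acid-catalysed opening of acylcyclopropanes with olefin or aryl participation, the Lewis acid opening of donor–acceptor cyclopropanes at their more substituted carbon, and the thujane-to-menthane and cyclosteroid enlargements of bicyclo[3.1.0]hexyl systems; what is new is their union on a doubly activated, purely alkyl-substituted cyclopropane inside a polyene. Ring B closes 6-endo-trig at the olefin and with SN2-like inversion at C10 through a chair, whereas ring A forms no new bond and arises by one-carbon enlargement of the five-membered ring. C10 is set by inversion at the cyclopropane carbon and C5 is carried over from 9, so that syn carbene addition followed by anti olefin attack equals the anti addition across the former E-C5=C10 olefin that a trans-decalin needs; C9 is set by the E geometry of C8=C9 in the chair (C11 equatorial, cis to the C10 methyl group), and C4 settles by enolisation with the sulfonyl group equatorial and is erased later. The step needs cleavage of C4–C10 rather than C4–C5, a stop after one ring, and the 7,8-olefin. These are secured because C10 is tertiary and C5 secondary, only C10 lies within six-ring reach of the olefin, the exocyclic sulfonyl group stabilises the departing carbanion whatever the orbital alignment of the ring ketone, the allylic pivalate lowers the nucleophilicity of C13=C14, and the weakly acidic medium favours the trisubstituted endocyclic olefin.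

Step 8
Reactants: 10 (4R,5S,9R,10S)-3-oxo-4-(phenylsulfonyl)-18,19-dinorlabda-7,13E-dien-15-yl pivalate
Product: 11 (4S,5S,9R,10S)-3-oxo-4-(phenylsulfonyl)-19-norlabda-7,13E-dien-15-yl pivalate (4-methyl equatorial, sulfonyl axial; the C4 configuration has no consequence)
Conditions: MeI, K2CO3, DMF, rt
Reagents that add atoms: iodomethane CI
Why: C-alkylation of the β-keto sulfone anion occurs only at the acidic C4, and the methyl group should enter from the face opposite the axial C10 methyl group.

Step 9
Reactants: 11 (4S,5S,9R,10S)-3-oxo-4-(phenylsulfonyl)-19-norlabda-7,13E-dien-15-yl pivalate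
Product: 13 (5S,9R,10S)-3-oxolabda-7,13E-dien-15-yl pivalate, via lithium enolate 12 (not isolated)
Conditions: lithium naphthalenide LiC10H8 (2.1 equiv, added to a persistent green colour), THF, −78 °C; then MeI (5 equiv), −78 to 0 °C
Reagents that add atoms: iodomethane CI
Why: Reductive cleavage of the α-sulfonyl ketone gives the C3–C4 enolate regiospecifically (the keto sulfone is reduced far more easily than the ester), and its methylation completes the gem-dimethyl group in a regiospecific reductive alkylation.

Step 10
Reactants: 13 (5S,9R,10S)-3-oxolabda-7,13E-dien-15-yl pivalate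
Product: 14 (3R,5S,9R,10S)-labda-7,13E-diene-3,15-diol
Conditions: LiAlH4, Et2O, 0 °C to rt; aqueous NaOH work-up
Reagents that add atoms: none
Why: Hydride should reach C3 along the axial trajectory on the face opposite the axial C4 and C10 methyl groups and give the equatorial (3R) alcohol, as is usual for 4,4-dimethyl-3-ketones, while the same reagent cleaves the pivalate.

Step 11
Reactants: 15 ω-pentadecalactone (oxacyclohexadecan-2-one)
Product: 16 15-bromopentadecanoic acid
Conditions: HBr (33 % in AcOH), 80 °C
Reagents that add atoms: hydrogen bromide Br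
Why: Acidic alkyl–oxygen cleavage of the protonated lactone by bromide (SN2 at the primary carbon) opens the ring to the ω-bromo acid.

Step 12
Reactants: 16 15-bromopentadecanoic acid
Product: 17 (14-carboxytetradecyl)triphenylphosphonium bromide
Conditions: PPh3, MeCN, reflux
Reagents that add atoms: triphenylphosphine c1ccc(cc1)P(c1ccccc1)c1ccccc1
Why: Quaternisation of PPh3 by a primary bromide is a standard SN2 entry to carboxyalkyl Wittig salts.

Step 13
Reactants: 15 ω-pentadecalactone (oxacyclohexadecan-2-one)
Product: 18 methyl 15-hydroxypentadecanoate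
Conditions: MeOH, H2SO4 (cat.), reflux
Reagents that add atoms: methanol CO
Why: Acid-catalysed transesterification in excess methanol opens the macrolactone.

Step 14
Reactants: 18 methyl 15-hydroxypentadecanoate
Product: 19 methyl 15-(tert-butyldiphenylsilyloxy)pentadecanoate
Conditions: t-BuPh2SiCl, imidazole, DMF, rt
Reagents that add atoms: tert-butyl(chloro)diphenylsilane CC(C)(C)[Si](Cl)(c1ccccc1)c1ccccc1
Why: Silylation of the primary alcohol installs a group that withstands ylide, hydrogenation and carbodiimide conditions and is removed by fluoride at the end.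

Step 15
Reactants: 19 methyl 15-(tert-butyldiphenylsilyloxy)pentadecanoate
Product: 20 15-(tert-butyldiphenylsilyloxy)pentadecanal
Conditions: i-Bu2AlH (1.05 equiv), CH2Cl2, −78 °C; aqueous potassium sodium tartrate
Reagents that add atoms: none
Why: Partial reduction of the methyl ester stops at the tetrahedral aluminium adduct at −78 °C and releases the aldehyde on work-up.

Step 16
Reactants: 17 (14-carboxytetradecyl)triphenylphosphonium bromide; 20 15-(tert-butyldiphenylsilyloxy)pentadecanal
Product: 22 (15Z)-30-(tert-butyldiphenylsilyloxy)triacont-15-enoic acid, via ylide carboxylate 21 (not isolated)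
Conditions: 17, NaN(SiMe3)2 (2.1 equiv), THF, 0 °C; then 20, −78 °C to rt; 1 M HCl work-up
Reagents that add atoms: none
Why: The Wittig reaction of the non-stabilised ylide carboxylate joins the two C15 halves to the C30 chain, and the olefin geometry is irrelevant because it is hydrogenated next.

Step 17
Reactants: 22 (15Z)-30-(tert-butyldiphenylsilyloxy)triacont-15-enoic acid
Product: 23 30-(tert-butyldiphenylsilyloxy)triacontanoic acid
Conditions: H2 (1 atm), 10 % Pd/C, EtOAc, rt
Reagents that add atoms: none
Why: Catalytic hydrogenation saturates the isolated disubstituted olefin and leaves the silyl ether and the acid untouched.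

Step 18
Reactants: 14 (3R,5S,9R,10S)-labda-7,13E-diene-3,15-diol; 23 30-(tert-butyldiphenylsilyloxy)triacontanoic acid
Product: 24 (3R,5S,9R,10S)-3-hydroxylabda-7,13E-dien-15-yl 30-(tert-butyldiphenylsilyloxy)triacontanoate
Conditions: 23 (1.0 equiv), DCC, DMAP (cat.), CH2Cl2, 0 °C to rt
Reagents that add atoms: none
Why: In the Steglich esterification the primary allylic C15 hydroxyl reacts much faster than the secondary C3 hydroxyl, which is shielded by the adjacent gem-dimethyl group.

Step 19
Reactants: 24 (3R,5S,9R,10S)-3-hydroxylabda-7,13E-dien-15-yl 30-(tert-butyldiphenylsilyloxy)triacontanoate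
Product: 25 (3R,5S,9R,10S)-3-hydroxylabda-7,13E-dien-15-yl 30-hydroxytriacontanoate (target)
Conditions: HF·pyridine, pyridine, THF, 0 °C to rt
Reagents that add atoms: none
Why: Buffered fluoride desilylation frees the terminal alcohol without touching the allylic ester, the olefins or the stereocentres.

## Compound list

1 | (2E,6E)-farnesol | CC(C)=CCC/C(C)=C/CC/C(C)=C/CO | starting material
2 | (2E,6E)-farnesyl pivalate | CC(C)=CCC/C(C)=C/CC/C(C)=C/COC(=O)C(C)(C)C | intermediate
3 | (2E,6E,10E)-12-hydroxy-3,7,11-trimethyldodeca-2,6,10-trien-1-yl pivalate | OC/C(C)=C/CC/C(C)=C/CC/C(C)=C/COC(=O)C(C)(C)C | intermediate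
4 | (2E,6E,10E)-12-bromo-3,7,11-trimethyldodeca-2,6,10-trien-1-yl pivalate | BrC/C(C)=C/CC/C(C)=C/CC/C(C)=C/COC(=O)C(C)(C)C | intermediate
5 | 1-(phenylsulfonyl)propan-2-one | CC(=O)CS(=O)(=O)c1ccccc1 | starting material
6 | sodium lithium 1,3-dianion of 1-(phenylsulfonyl)propan-2-one | [CH2-]C(=O)[CH-]S(=O)(=O)c1ccccc1.[Na+].[Li+] | intermediate
7 | (2E,6E,10E)-3,7,11-trimethyl-14-oxo-15-(phenylsulfonyl)pentadeca-2,6,10-trien-1-yl pivalate | O=C(CS(=O)(=O)c1ccccc1)CC/C(C)=C/CC/C(C)=C/CC/C(C)=C/COC(=O)C(C)(C)C | intermediate
8 | (2E,6E,10E)-15-diazo-3,7,11-trimethyl-14-oxo-15-(phenylsulfonyl)pentadeca-2,6,10-trien-1-yl pivalate | O=C(C(=[N+]=[N-])S(=O)(=O)c1ccccc1)CC/C(C)=C/CC/C(C)=C/CC/C(C)=C/COC(=O)C(C)(C)C | intermediate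
9 | (2E,6E)-3,7-dimethyl-9-[(1S,5S,6S)-5-methyl-2-oxo-1-(phenylsulfonyl)bicyclo[3.1.0]hexan-6-yl]nona-2,6-dien-1-yl pivalate | O=C1CC[C@@]2(C)[C@H](CC/C(C)=C/CC/C(C)=C/COC(=O)C(C)(C)C)[C@@]12S(=O)(=O)c3ccccc3 | intermediate
10 | (4R,5S,9R,10S)-3-oxo-4-(phenylsulfonyl)-18,19-dinorlabda-7,13E-dien-15-yl pivalate | CC1=CC[C@@H]2[C@@H](S(=O)(=O)c3ccccc3)C(=O)CC[C@@]2(C)[C@@H]1CC/C(C)=C/COC(=O)C(C)(C)C | intermediate
11 | (4S,5S,9R,10S)-3-oxo-4-(phenylsulfonyl)-19-norlabda-7,13E-dien-15-yl pivalate | CC1=CC[C@@H]2[C@](C)(S(=O)(=O)c3ccccc3)C(=O)CC[C@@]2(C)[C@@H]1CC/C(C)=C/COC(=O)C(C)(C)C | intermediate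
12 | lithium C3–C4 enolate of the 4-methyl-3-ketone | CC1=CC[C@@H]2C(C)=C([O-])CC[C@@]2(C)[C@@H]1CC/C(C)=C/COC(=O)C(C)(C)C.[Li+] | intermediate
13 | (5S,9R,10S)-3-oxolabda-7,13E-dien-15-yl pivalate | CC1=CC[C@@H]2C(C)(C)C(=O)CC[C@@]2(C)[C@@H]1CC/C(C)=C/COC(=O)C(C)(C)C | intermediate
14 | (3R,5S,9R,10S)-labda-7,13E-diene-3,15-diol | CC1=CC[C@@H]2C(C)(C)[C@H](O)CC[C@@]2(C)[C@@H]1CC/C(C)=C/CO | intermediate
15 | ω-pentadecalactone (oxacyclohexadecan-2-one) | O=C1CCCCCCCCCCCCCCO1 | starting material
16 | 15-bromopentadecanoic acid | OC(=O)CCCCCCCCCCCCCCBr | intermediate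
17 | (14-carboxytetradecyl)triphenylphosphonium bromide | OC(=O)CCCCCCCCCCCCCC[P+](c1ccccc1)(c1ccccc1)c1ccccc1.[Br-] | intermediate
18 | methyl 15-hydroxypentadecanoate | COC(=O)CCCCCCCCCCCCCCO | intermediate
19 | methyl 15-(tert-butyldiphenylsilyloxy)pentadecanoate | COC(=O)CCCCCCCCCCCCCCO[Si](c1ccccc1)(c1ccccc1)C(C)(C)C | intermediate
20 | 15-(tert-butyldiphenylsilyloxy)pentadecanal | O=CCCCCCCCCCCCCCCO[Si](c1ccccc1)(c1ccccc1)C(C)(C)C | intermediate
21 | sodium 15-(triphenylphosphoranylidene)pentadecanoate | [O-]C(=O)CCCCCCCCCCCCCC=P(c1ccccc1)(c1ccccc1)c1ccccc1.[Na+] | intermediate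
22 | (15Z)-30-(tert-butyldiphenylsilyloxy)triacont-15-enoic acid | OC(=O)CCCCCCCCCCCCC/C=C\CCCCCCCCCCCCCCO[Si](c1ccccc1)(c1ccccc1)C(C)(C)C | intermediate
23 | 30-(tert-butyldiphenylsilyloxy)triacontanoic acid | OC(=O)CCCCCCCCCCCCCCCCCCCCCCCCCCCCCO[Si](c1ccccc1)(c1ccccc1)C(C)(C)C | intermediate
24 | (3R,5S,9R,10S)-3-hydroxylabda-7,13E-dien-15-yl 30-(tert-butyldiphenylsilyloxy)triacontanoate | CC1=CC[C@@H]2C(C)(C)[C@H](O)CC[C@@]2(C)[C@@H]1CC/C(C)=C/COC(=O)CCCCCCCCCCCCCCCCCCCCCCCCCCCCCO[Si](c1ccccc1)(c1ccccc1)C(C)(C)C | intermediate
25 | (3R,5S,9R,10S)-3-hydroxylabda-7,13E-dien-15-yl 30-hydroxytriacontanoate | CC1=CC[C@@H]2C(C)(C)[C@H](O)CC[C@@]2(C)[C@@H]1CC/C(C)=C/COC(=O)CCCCCCCCCCCCCCCCCCCCCCCCCCCCCO | target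

## Step count and risks

Total step count: 19.

Longest linear sequence: 12 steps (steps 1–10, 18, 19).

**Step 7.**
- What may go wrong: cleavage of the other cyclopropane bond, proton loss from the C10 cation before ring closure, unselective proton loss at the C8 cation, or a third ring closure.
- The fallback sets out from 9 and separates the two events, using known chemistry only.
- The cyclopropane would first be ring-enlarged alone by hydrochlorination with pyridinium chloride in MeCN. This is the known opening of activated cyclopropanes by halide at the carbon that best carries positive charge, and the trisubstituted olefins are inert to this reagent. It would give the ring-enlarged tertiary C10 chloride, (2E,6E)-9-[2-chloro-2-methyl-5-oxo-6-(phenylsulfonyl)cyclohexyl]-3,7-dimethylnona-2,6-dien-1-yl pivalate F1.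
- Halide abstraction with AgBF4 and 2,6-di-tert-butylpyridine in CH2Cl2 at −78 °C is the known start of cation–olefin cyclisations from tertiary halides. It would then close ring B from the free C10 cation.
- In that cation the equatorial side chain on C5 and the chair closure familiar from monocyclic terpenoid cations again lead to the trans-decalin. The route is rejoined at 10.

**Step 6.**
- What may go wrong: insufficient face selection by the catalyst on a trisubstituted olefin, or diversion of the carbenoid to more remote olefins.
- The fallback sets out from 8 and gives up asymmetric catalysis.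
- Decomposition with achiral Cu(acac)2 in refluxing toluene keeps the stereospecific syn addition. It should give 9 together with its mirror image, the (1R,5R,6R)-cyclopropane F2.
- The two would be separated by preparative chromatography on a chiral stationary phase, and the route is rejoined at 9.

**Step 9.**
- What may go wrong: proton transfer to the enolate before methylation, O-methylation, or electron transfer to the allylic pivalate when excess reductant is present.
- The fallback sets out from 11 and separates enolate formation from alkylation.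
- The enolate made with lithium naphthalenide would be trapped with Me3SiCl and isolated as the regiodefined trimethylsilyl enol ether F3.
- This would then be methylated with MeI and benzyltrimethylammonium fluoride under aprotic conditions (fluoride-mediated alkylation of enol silanes). The route is rejoined at 13.

## Further compounds

F1 | step 7 | (2E,6E)-9-[2-chloro-2-methyl-5-oxo-6-(phenylsulfonyl)cyclohexyl]-3,7-dimethylnona-2,6-dien-1-yl pivalate, chloride on the face opposite the broken C4–C10 bond | O=C1CC[C@@](C)(Cl)[C@H](CC/C(C)=C/CC/C(C)=C/COC(=O)C(C)(C)C)[C@H]1S(=O)(=O)c2ccccc2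
F2 | step 6 | (2E,6E)-3,7-dimethyl-9-[(1R,5R,6R)-5-methyl-2-oxo-1-(phenylsulfonyl)bicyclo[3.1.0]hexan-6-yl]nona-2,6-dien-1-yl pivalate | O=C1CC[C@]2(C)[C@@H](CC/C(C)=C/CC/C(C)=C/COC(=O)C(C)(C)C)[C@]12S(=O)(=O)c3ccccc3
F3 | step 9 | (5S,9R,10S)-3-(trimethylsilyloxy)-19-norlabda-3,7,13E-trien-15-yl pivalate | CC1=CC[C@@H]2C(C)=C(O[Si](C)(C)C)CC[C@@]2(C)[C@@H]1CC/C(C)=C/COC(=O)C(C)(C)C
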